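The runs are calculated from invented constants, and the scatter is random.

- At early times the substrate decays first order. Saturday's run has 42% left at 0.208 d, so I read 4.17 d⁻¹, a half-life of 0.166 d. Target reads 7% there, so I take the missing 51.0% to be an unseen intermediate.

all flasks: catalyst 9.2 mM
- Saturday's: substrate 0.46 M; reagent 0.46 M; run made earlier
- Wednesday's: substrate 0.23 M; reagent 0.46 M; run made earlier
- Monday's: substrate 0.92 M; reagent 0.46 M; run made earlier
- Tuesday's: substrate 0.46 M; reagent 0.69 M; run made earlier
- zeta: substrate 0.46 M; reagent 0.460 M; everything together at the start; time 4.0 d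
- theta: substrate 0.46 M (fed, over 40 h); reagent 0.460 M; all else is in the flask from the start; the feed brings no volume worth counting; time 4.0 d
- beta: substrate 0.46 M; reagent 0.460 M (fed, over 4.0 h); all else is in the flask from the start; the feed brings no volume worth counting; time 4.0 d
- alpha: substrate 0.46 M; reagent 0.460 M (fed, over 40 h); all else is in the flask from the start; the feed brings no volume worth counting; time 4.0 d

| run | time / d | target / % | substrate / % |
|---|---|---|---|
| Saturday's | 0.208 | 7 | 42 |
| Saturday's | 0.625 | 14 | 10 |
| Saturday's | 1.04 | 23 | 1 |
| Saturday's | 1.67 | 29 | 2 |
| Saturday's | 2.50 | 36 | 0 |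
| Wednesday's | 0.333 | 7 | 24 |
| Wednesday's | 0.625 | 18 | 11 |
| Wednesday's | 1.04 | 28 | 3 |
| Wednesday's | 2.00 | 37 | 0 |
| Wednesday's | 4.00 | 51 | 2 |
| Monday's | 0.833 | 18 | 5 |
| Monday's | 1.67 | 23 | 0 |
| Monday's | 2.50 | 28 | 1 |
| Monday's | 3.00 | 29 | 1 |
| Monday's | 4.00 | 29 | 0 |
| Tuesday's | 0.333 | 13 | 22 |
| Tuesday's | 1.04 | 27 | 1 |
| Tuesday's | 1.67 | 35 | 0 |
| Tuesday's | 3.00 | 43 | 1 |
| Tuesday's | 4.00 | 46 | 0 |

(each reading ± 1.5 percentage points)

- a reading or a percentage of target counts all its forms, free or not

* the best flask by amount of target, in percent of the substrate charged; "all alike" if 1.5 percentage points covers them all (zeta / theta / beta / alpha / all alike)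
* amount of target at the end, in percent of the substrate charged, zeta
* amount of target at the end, in percent of the substrate charged, theta
* amount of target at the end, in percent of the substrate charged, beta
* amount of target at the end, in percent of the substrate charged, alpha

- With the main steps alone, substrate gives intermediate, and intermediate plus reagent gives target one to one. Zeta's equal charges would then allow 100% target.
- Monday's run disagrees with that. Its last two readings stand level, at 29% and 29%, with target equal to 58.0% of its reagent, so reagent seems to be lost elsewhere.
- So I add one process, reagent lost to itself at second order. At fixed catalyst, reagent lost per reagent used for target is then a constant, a selectivity factor, times u = c(reagent)/c(intermediate).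
- I work with the fraction of intermediate left. Integrating gives f = 1/√(1 + 2u) once reagent is gone, for a factor of 3, which I choose by hand because Monday's run then has an estimated end value of 29.3% against its reading of 29%.
- Wednesday's estimated end value of 55.3% stands above its 51%, which was still rising at 4.00 d.
- For zeta, my estimated end value of target, 1 − f from the starting u, is 42.3%.
- Then I add the feeds. After 4.0 h, counting the reagent in each flask as not yet used and the intermediate as the substrate already reacted, theta has u near 35.8, while alpha has about 0.200, far lower. So I put alpha above zeta, theta below it, and beta close to zeta.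
- The forecast differs. It says “The fade therefore follows target made” and gives zeta as best: zeta 42%, theta 38%, beta 41%, alpha 36%.
- The simulation gives alpha as best: zeta 39.8%, theta 26.2%, beta 42.3%, alpha 49.6%.

    substrate + catalyst → catalyst + intermediate (k = 0.318 L mol⁻¹ min⁻¹)
    reagent + catalyst + intermediate → catalyst + target (k = 0.127 L² mol⁻² min⁻¹)
    reagent + target ⇌ idle adduct, settled at all times (K = 0.760 L mol⁻¹)
    2 reagent → self-condensation product (k = 0.00118 L mol⁻¹ min⁻¹)

- Alpha stands above my estimate of 42.3% for zeta, and it has not come to rest. At 4.00 d it holds 8.59% of its reagent and 50.4% intermediate, so u is 0.170. The fraction-left rule then adds 6.88%, giving 56.5%, and the computed value at 40.0 d is 58.1%.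
- The same reckoning serves theta read later. At the end of its feed, 1.67 d, theta holds 19.6% of its reagent, 13.5% target, and 86.5% as substrate plus intermediate, so u is 0.226 and the rule gives 28.2%. The computed value at 10 d is 29.9%.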